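## Retrosynthetic overview

1. Enabling feature: ring B (C1–C2–C3–C4–C4a–C8a) is a cyclohexene whose only double bond, C4a=C8a, is an edge of aromatic ring A. It carries an aryl group on C1 and trans one-carbon arms on C2 and C3. This is the retron of an o-quinodimethane/fumarate Diels–Alder reaction, so C1–C2 and C3–C4 are cut together.
2. The diene is stored as a strained benzocyclobutene, racemic trans-2-aryl-4,5-dimethoxybenzocyclobutenol. Its temporary OH (future C4) lowers the opening temperature, fixes the (E,E) diene geometry and steers the endo orientation, and it leaves in the last step together with the catechol benzyl groups.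
3. The C2–C3 unit is the C2-symmetric N,N'-fumaroylbis[(2R)-bornane-10,2-sultam] (camphor chiral pool). It sets the absolute configuration and is reduced off to the two CH2OH groups.
4. The benzocyclobutenol comes from 2-bromo-4,5-dimethoxybenzaldehyde and 3,4-bis(benzyloxy)benzyl chloride through a trans-stilbene oxide and a Br/Li exchange cyclisation.
5. Ring order: rings A and C (the pendant aryl) are bought, then oxirane (temporary), cyclobutene (temporary), and ring B last.

Key step: step 5

Remark on the chemistry: the tetralin numbering of the target (C1 bears the aryl group, C4 is the benzylic CH2) is used for all tetralins. Compounds 5 to 7 are racemic and drawn as one enantiomer, which is harmless because both stereocentres of 7 become sp2 centres in 12. Compounds 1, 3, 8 and 9 are taken as commercial.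

## Route

Step 1
Reactants: 1 3,4-bis(benzyloxy)benzyl chloride
Product: 2 1-[3,4-bis(benzyloxy)benzyl]tetrahydrothiophenium chloride
Conditions: tetrahydrothiophene (1.5 equiv), MeCN, 40 °C; Et2O trituration
Reagents that add atoms: tetrahydrothiophene, C1CCSC1
Why: Alkylation of a sulfide by an activated benzylic chloride (sulfonium salt formation, SN2) is standard chemistry and creates no stereocentre.

Step 2
Reactants: 2 1-[3,4-bis(benzyloxy)benzyl]tetrahydrothiophenium chloride; 3 2-bromo-4,5-dimethoxybenzaldehyde
Product: 5 rac-trans-2-(2-bromo-4,5-dimethoxyphenyl)-3-[3,4-bis(benzyloxy)phenyl]oxirane, via sulfonium ylide 4 (not isolated)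
Conditions: KOH (powder, 2 equiv), MeCN/H2O 9:1, 0 °C to rt; filtration through basic Al2O3
Reagents that add atoms: none
Why: Corey–Chaykovsky-type epoxidation with a semi-stabilised benzylic sulfonium ylide, in which reversible betaine formation should channel the reaction to the trans-oxirane (the two new stereocentres are set relative to each other, racemic).

Step 3
Reactants: 5 rac-trans-2-(2-bromo-4,5-dimethoxyphenyl)-3-[3,4-bis(benzyloxy)phenyl]oxirane
Product: 7 rac-trans-8-[3,4-bis(benzyloxy)phenyl]-3,4-dimethoxybicyclo[4.2.0]octa-1,3,5-trien-7-ol, via aryllithium 6 (not isolated)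
Conditions: n-BuLi (1.05 equiv), THF, −90 °C, 10 min; MgBr2·OEt2 (1.5 equiv), −78 to 0 °C; aq NH4Cl
Reagents that add atoms: none
Why: Parham-type cyclisation in which Br/Li exchange outruns attack on the oxirane and the MgBr2-activated oxirane is then opened by the ortho carbanion at the carbon that carries the bis(benzyloxy)phenyl group, as known for o-bromostilbene oxides, the trans alcohol being expected because the aryl and O-metal groups avoid each other on the flat four-membered ring.

Step 4
Reactants: 8 fumaryl chloride; 9 (1S)-(−)-2,10-camphorsultam [(2R)-bornane-10,2-sultam, 2 equiv]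
Product: 11 N,N'-fumaroylbis[(2R)-bornane-10,2-sultam], via sodium sultamide 10 (not isolated)
Conditions: NaH (2.1 equiv), toluene, 0 °C to rt; then 8 (1 equiv), rt; recrystallisation
Reagents that add atoms: none
Why: N-Acylation of the sultam sodium salt with a diacid chloride keeps the E alkene, and all stereocentres come from the camphor-derived auxiliary.

Step 5
Reactants: 7 rac-trans-8-[3,4-bis(benzyloxy)phenyl]-3,4-dimethoxybicyclo[4.2.0]octa-1,3,5-trien-7-ol; 11 N,N'-fumaroylbis[(2R)-bornane-10,2-sultam]
Product: 13 (1S,2R,3S,4S)-1-[3,4-bis(benzyloxy)phenyl]-4-hydroxy-6,7-dimethoxytetralin-2,3-dicarbonyl bis[(2R)-bornane-10,2-sultam] imide (1,2-trans 2,3-trans 3,4-cis), via (E,E)-hydroxy-o-quinodimethane 12 (not isolated)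
Conditions: 11 (1 equiv), degassed toluene, 85 °C, argon; 7 (1.3 equiv) added over 6 h; crystallisation
Reagents that add atoms: none
Why: Heating releases the ring strain of the cyclobutene in 7 through a conrotatory 4π electrocyclic opening in which, from the trans isomer, the donor OH and the aryl group both rotate outward, so that only the (E,E)-dienol 12 should form, and 12 is trapped at once by the doubly activated alkene of 11 in a concerted [4+2] cycloaddition that restores the aromaticity of ring A. The closest known reaction types are the thermolysis of 2-arylbenzocyclobutenol derivatives with Diels–Alder capture of the o-quinodimethane, the addition of α-hydroxy-α'-aryl-o-quinodimethanes to chiral fumarates, and the uncatalysed Diels–Alder reactions of 11 with simple dienes. Ring B is closed in an intermolecular suprafacial–suprafacial [4+2] mode that makes C1–C2 and C3–C4 together, while the four-membered ring is lost. C2 and C3 come out trans because the E geometry of the fumaroyl unit is carried over, and their absolute sense is set by the two (2R)-sultam units, which in the unchelated conformation (C=O anti to SO2, s-cis enoyl) both shield the Si,Si face and leave the Re,Re face open. C4 and C1 are set by the orientation of the diene: the carbonyl next to the carbinol terminus sits endo (hydrogen bond from the dienol OH plus secondary orbital overlap), which places OH cis to the C3 acyl group and forces the other carbonyl exo at the aryl terminus, hence the 1,2-trans relation. The step needs face selectivity, this one endo/exo orientation and capture faster than tautomerisation of 12 to the aldehyde; the C2 symmetry of 11 removes any regiochemical question, the OH/aryl difference between the diene termini secures the orientation, slow addition of 7 keeps the dienol concentration low, and the crystalline sultam adduct allows removal of minor diastereomers.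

Step 6
Reactants: 13 Diels–Alder adduct
Product: 14 (1S,2R,3R,4S)-1-[3,4-bis(benzyloxy)phenyl]-2,3-bis(hydroxymethyl)-6,7-dimethoxytetralin-4-ol
Conditions: LiAlH4 (6 equiv), THF, 0 °C to rt; H2O/aq NaOH work-up
Reagents that add atoms: none
Why: Reductive cleavage of N-acylsultams with LiAlH4 gives the primary alcohols directly and returns the auxiliary, hydride attack being faster than enolisation so that C2 and C3 keep their configuration while the benzyl ethers and the C4 alkoxide are inert.

Step 7
Reactants: 14 (1S,2R,3R,4S)-1-[3,4-bis(benzyloxy)phenyl]-2,3-bis(hydroxymethyl)-6,7-dimethoxytetralin-4-ol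
Product: 15 4-[(1S,2R,3R)-2,3-bis(hydroxymethyl)-6,7-dimethoxy-1,2,3,4-tetrahydronaphthalen-1-yl]benzene-1,2-diol (target)
Conditions: H2 (3 bar), Pd/C (10 wt% Pd), EtOH/AcOH 4:1, 40 °C
Reagents that add atoms: none
Why: Heterogeneous catalytic hydrogenolysis cleaves the two aryl benzyl ethers and the C4–OH bond, a secondary benzylic alcohol activated by the para methoxy group on C7, without touching C1, C2 or C3, so the temporary stereocentre C4 vanishes and the three others remain.

## Compound list

1 | 3,4-bis(benzyloxy)benzyl chloride | ClCc1ccc(OCc2ccccc2)c(OCc2ccccc2)c1 | starting material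
2 | 1-[3,4-bis(benzyloxy)benzyl]tetrahydrothiophenium chloride | [Cl-].C(c1ccc(OCc2ccccc2)c(OCc2ccccc2)c1)[S+]1CCCC1 | intermediate
3 | 2-bromo-4,5-dimethoxybenzaldehyde | COc1cc(Br)c(C=O)cc1OC | starting material
4 | 3,4-bis(benzyloxy)benzylide of tetrahydrothiophenium (sulfonium ylide, formed in the flask) | [CH-](c1ccc(OCc2ccccc2)c(OCc2ccccc2)c1)[S+]1CCCC1 | intermediate
5 | rac-trans-(2R*,3R*)-2-(2-bromo-4,5-dimethoxyphenyl)-3-[3,4-bis(benzyloxy)phenyl]oxirane | COc1cc(Br)c(cc1OC)[C@H]1O[C@@H]1c1ccc(OCc2ccccc2)c(OCc2ccccc2)c1 | intermediate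
6 | aryllithium from Br/Li exchange of 5 (formed in the flask) | COc1cc([Li])c(cc1OC)[C@H]1O[C@@H]1c1ccc(OCc2ccccc2)c(OCc2ccccc2)c1 | intermediate
7 | rac-trans-(7R*,8S*)-8-[3,4-bis(benzyloxy)phenyl]-3,4-dimethoxybicyclo[4.2.0]octa-1,3,5-trien-7-ol | COc1cc2c(cc1OC)[C@H](O)[C@H]2c1ccc(OCc3ccccc3)c(OCc3ccccc3)c1 | intermediate
8 | fumaryl chloride | O=C(Cl)/C=C/C(=O)Cl | starting material
9 | (1S)-(−)-2,10-camphorsultam, (2R)-bornane-10,2-sultam | CC1(C)[C@@H]2CC[C@]13CS(=O)(=O)N[C@@H]3C2 | starting material
10 | sodium salt of 9 (formed in the flask) | [Na+].CC1(C)[C@@H]2CC[C@]13CS(=O)(=O)[N-][C@@H]3C2 | intermediate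
11 | N,N'-fumaroylbis[(2R)-bornane-10,2-sultam] | CC1(C)[C@@H]2CC[C@]13CS(=O)(=O)N([C@@H]3C2)C(=O)/C=C/C(=O)N1[C@@H]2C[C@H]3CC[C@]2(CS1(=O)=O)C3(C)C | intermediate
12 | (E)-[(6E)-6-[3,4-bis(benzyloxy)benzylidene]-3,4-dimethoxycyclohexa-2,4-dien-1-ylidene]methanol, the (E,E)-hydroxy-o-quinodimethane (formed in the flask) | COC1=C/C(=C\O)/C(=C/c2ccc(OCc3ccccc3)c(OCc3ccccc3)c2)C=C1OC | intermediate
13 | (1S,2R,3S,4S) Diels–Alder adduct, 1,2-trans, 2,3-trans, 3,4-cis, both carbonyl groups bound to the sultam nitrogen | COc1cc2c(cc1OC)[C@H](c1ccc(OCc3ccccc3)c(OCc3ccccc3)c1)[C@@H](C(=O)N1[C@@H]3C[C@H]4CC[C@]3(CS1(=O)=O)C4(C)C)[C@H](C(=O)N1[C@@H]3C[C@H]4CC[C@]3(CS1(=O)=O)C4(C)C)[C@@H]2O | intermediate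
14 | (1S,2R,3R,4S)-1-[3,4-bis(benzyloxy)phenyl]-2,3-bis(hydroxymethyl)-6,7-dimethoxytetralin-4-ol | COc1cc2c(cc1OC)[C@H](c1ccc(OCc3ccccc3)c(OCc3ccccc3)c1)[C@@H](CO)[C@H](CO)[C@@H]2O | intermediate
15 | 4-[(1S,2R,3R)-2,3-bis(hydroxymethyl)-6,7-dimethoxy-1,2,3,4-tetrahydronaphthalen-1-yl]benzene-1,2-diol | COc1cc2c(cc1OC)[C@H](c1ccc(O)c(O)c1)[C@@H](CO)[C@H](CO)C2 | target

## Step count and risks

Total step count: 7. Longest linear sequence: 6 (steps 1, 2, 3, 5, 6, 7). Step 4 is a one-step side branch.

Steps most likely to fail:

**Step 5.**
- What may go wrong: face selectivity may erode at the temperature that ring opening needs, the competing orientation with the carbonyl endo at the aryl terminus may intrude, or the dienol may tautomerise before capture.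
- Fallback: it sets out from 7 and comes back at 13. The diene is made by light at low temperature instead of by heat.
- First, 7 is isomerised with catalytic KOt-Bu in THF at 0 °C (alkoxide-accelerated ring opening and proton transfer) to 2-[3,4-bis(benzyloxy)benzyl]-4,5-dimethoxybenzaldehyde F1.
- F1 is then irradiated (365 nm LED, CH2Cl2, −40 °C) in the presence of 11. Photoenolisation delivers the same dienol 12, and a photoenolisation/Diels–Alder sequence gives 13 under conditions where auxiliary control is at its strongest.

**Step 3.**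
- What may go wrong: Lewis acid-induced rearrangement of the very electron-rich oxirane (hydride or aryl shift) may occur before ring closure, or the cis alcohol may form.
- Fallback: it sets out from 1 and 3 and comes back at 13. The oxirane and the four-membered ring are bypassed, and the diene is stored as a sulfone.
- Compound 1 is converted with Zn dust and LiCl in THF into [3,4-bis(benzyloxy)benzyl]zinc chloride F2. A Negishi coupling with 3 (Pd(OAc)2, SPhos, THF, rt) gives the aldehyde F1.
- Irradiation of F1 in SO2-saturated benzene traps the photoenol as rac-cis-3-[3,4-bis(benzyloxy)phenyl]-1-hydroxy-5,6-dimethoxy-1,3-dihydrobenzo[c]thiophene 2,2-dioxide F3.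
- Heating F3 with 11 in toluene under an argon sweep extrudes SO2 cheletropically to 12, which adds to 11 to give 13.

**Step 7.**
- What may go wrong: acid-promoted dehydration across C3–C4 followed by unselective re-hydrogenation would lose the C3 configuration, or the C4–O cleavage may stay incomplete.
- Fallback: it sets out from 14 and comes back at 15. The two tasks are separated.
- Ionic hydrogenation (Et3SiH, BF3·OEt2, CH2Cl2, −40 °C) captures the C4 cation with hydride. It gives (1S,2R,3R)-1-[3,4-bis(benzyloxy)phenyl]-2,3-bis(hydroxymethyl)-6,7-dimethoxytetralin F4.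
- Neutral debenzylation (H2, 1 bar, Pd/C, EtOH, rt) then gives 15.

Further compounds
F1 | step 5 | 2-[3,4-bis(benzyloxy)benzyl]-4,5-dimethoxybenzaldehyde | COc1cc(C=O)c(Cc2ccc(OCc3ccccc3)c(OCc3ccccc3)c2)cc1OC
F2 | step 3 | [3,4-bis(benzyloxy)benzyl]zinc chloride | Cl[Zn]Cc1ccc(OCc2ccccc2)c(OCc2ccccc2)c1
F3 | step 3 | rac-cis-3-[3,4-bis(benzyloxy)phenyl]-1-hydroxy-5,6-dimethoxy-1,3-dihydrobenzo[c]thiophene 2,2-dioxide | COc1cc2c(cc1OC)[C@H](O)S(=O)(=O)[C@@H]2c1ccc(OCc3ccccc3)c(OCc3ccccc3)c1
F4 | step 7 | (1S,2R,3R)-1-[3,4-bis(benzyloxy)phenyl]-2,3-bis(hydroxymethyl)-6,7-dimethoxytetralin | COc1cc2c(cc1OC)[C@H](c1ccc(OCc3ccccc3)c(OCc3ccccc3)c1)[C@@H](CO)[C@H](CO)C2
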